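## Retrosynthetic overview

1. The target comes from enol triflate **23** by Negishi methylation (C17, fixes C7=C8). The equatorial C2–O is set earlier by hydroboration of a ring A C2=C3 alkene.
2. Ring B comes from a one-carbon ring expansion of trans-hydrindenone **14**: the side-chain carbon C9 is inserted between C8 and the quaternary C10 by a selenium-triggered semipinacol 1,2-shift. This step also joins core and side chain.
3. Ring A of **14** is closed by ring-closing metathesis of diene **13**. **13** comes from an enantioselective conjugate reverse-prenylation/enolate allylation of 2-methylcyclopent-2-enone (new step; sets C5 and C10).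
4. The side chain comes from (S)-5-methyloxepan-2-one, made by Baeyer–Villiger desymmetrisation of 4-methylcyclohexanone (sets C13).
5. Order of rings: cyclopentanone (bought) → ring A (metathesis) → ring B (expansion of the five-membered ring).

Assumption: labdane numbering (C1–C20) is used for positions; the target is read as (2R,5R,9R,10R,13S), with trans ring fusion and the 2-acetoxy group equatorial (trans to C20).

## Route

Step 1
Reactants: 1 4-methylcyclohexan-1-one
Product: 2 (5S)-5-methyloxepan-2-one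
Conditions: cyclohexanone monooxygenase (EC 1.14.13.22, Acinetobacter calcoaceticus NCIMB 9871), NADP+ (cat.), alcohol dehydrogenase, i-PrOH (cosubstrate), air, Tris buffer pH 8.5, 25 °C
Reagents that add atoms: dioxygen O=O
Why: Enzymatic Baeyer–Villiger oxidation desymmetrises the prochiral ketone, and this enzyme is known to give the (S)-lactone in high ee, which sets C13.

Step 2
Reactants: 2 (5S)-5-methyloxepan-2-one
Product: 3 (4S)-6-hydroxy-4-methylhexanal
Conditions: i-Bu2AlH (1.05 equiv), CH2Cl2, −78 °C; aq. Rochelle salt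
Reagents that add atoms: none
Why: Half-reduction of a lactone with DIBAL-H stops at the lactol, which for a seven-membered ring lies largely on the open hydroxy-aldehyde side; C13 is untouched.

Step 3
Reactants: 3 (4S)-6-hydroxy-4-methylhexanal
Product: 4 (3S)-3-methyl-6,6-bis(phenylselanyl)hexan-1-ol
Conditions: PhSeH (2.2 equiv), ZnCl2 (0.3 equiv), CH2Cl2, 20 °C
Reagents that add atoms: benzeneselenol [SeH]c1ccccc1
Why: Lewis-acid-catalysed selenoacetalisation of the aldehyde gives the precursor of an α-seleno carbanion; the free primary alcohol is tolerated.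

Step 4
Reactants: 4 (3S)-3-methyl-6,6-bis(phenylselanyl)hexan-1-ol
Product: 5 tert-butyl(dimethyl){[(3S)-3-methyl-6,6-bis(phenylselanyl)hexyl]oxy}silane
Conditions: TBSCl, imidazole, DMF, 20 °C
Reagents that add atoms: tert-butyl(chloro)dimethylsilane CC(C)(C)[Si](C)(C)Cl
Why: Standard silyl protection of the primary alcohol, needed for the organolithium and enolate steps.

Step 5
Reactants: 6 1-chloro-3-methylbut-2-ene
Product: 8 trimethyl(3-methylbut-2-en-1-yl)silane, via prenylmagnesium chloride 7 (not isolated)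
Conditions: Mg turnings, Me3SiCl, THF, 0 → 20 °C
Reagents that add atoms: chlorotrimethylsilane C[Si](C)(C)Cl
Why: Barbier-type Grignard formation and silylation at the unhindered allyl terminus gives the primary allylsilane; the silyl group is only an activating auxiliary.

Step 6
Reactants: 9 2-methylcyclopent-2-en-1-one; 8 trimethyl(3-methylbut-2-en-1-yl)silane; 10 3-bromoprop-1-ene
Product: 13 (2R,3R)-2-methyl-3-(2-methylbut-3-en-2-yl)-2-(prop-2-en-1-yl)cyclopentan-1-one, via silyl enol ether 11 (not isolated), via lithium enolate 12 (not isolated)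
Conditions: 1-(2-methylphenyl)-3,3-diphenyltetrahydro-1H,3H-pyrrolo[1,2-c][1,3,2]oxazaborole (20 mol %, as whichever enantiomer delivers (3R)-11) + Tf2NH (17 mol %), Ph3PO (20 mol %), toluene, −78 → −40 °C; then THF, MeLi (1.4 equiv), 0 → 20 °C; then DMPU, 10 (3 equiv), −78 → 0 °C
Reagents that add atoms: none
Why: Proposed new method: an enantioselective Hosomi–Sakurai conjugate reverse-prenylation in which the cationic oxazaborolidinium Lewis acid binds the enone carbonyl and shields one face, the allylsilane attacks the β-carbon through its γ-carbon (SE2′) to form the C5–C4 bond with the gem-dimethyl carbon already quaternary, and the β-silyl cation passes Me3Si to the enolate oxygen (Ph3PO shuttles silyl and suppresses achiral silyl-cation catalysis) to give regiodefined enol ether 11; MeLi then unmasks enolate 12, which is allylated anti to the bulky C5 substituent so that quaternary C10 is set trans; the closest known reactions are TiCl4-promoted racemic Sakurai additions of prenylsilane to cyclic enones and oxazaborolidinium-catalysed enantioselective Mukaiyama–Michael and Diels–Alder reactions of cyclic enones.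

Step 7
Reactants: 13 (2R,3R)-2-methyl-3-(2-methylbut-3-en-2-yl)-2-(prop-2-en-1-yl)cyclopentan-1-one
Product: 14 (3aR,7aR)-4,4,7a-trimethyl-2,3,3a,4,7,7a-hexahydro-1H-inden-1-one
Conditions: second-generation Grubbs catalyst RuCl2(=CHPh)(H2IMes)(PCy3) (3 mol %), CH2Cl2 (5 mM), 40 °C
Reagents that add atoms: none
Why: Ring-closing metathesis of the allyl and 1,1-dimethylallyl groups closes ring A as the C2=C3 cyclohexene across the trans substituents, driven by loss of ethene and creating no new stereocentre.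

Step 8
Reactants: 5 tert-butyl(dimethyl){[(3S)-3-methyl-6,6-bis(phenylselanyl)hexyl]oxy}silane; 14 (3aR,7aR)-4,4,7a-trimethyl-2,3,3a,4,7,7a-hexahydro-1H-inden-1-one
Product: 16 (1R,3aR,7aR)-1-[(4S)-6-{[tert-butyl(dimethyl)silyl]oxy}-4-methyl-1-(phenylselanyl)hexyl]-4,4,7a-trimethyl-2,3,3a,4,7,7a-hexahydro-1H-inden-1-ol (both epimers at the selenium-bearing carbon), via lithio selenide 15 (not isolated)
Conditions: 5 (1.3 equiv), n-BuLi (1.25 equiv), THF, −78 °C; then 14, −78 → −40 °C; H2O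
Reagents that add atoms: none
Why: Selenium–lithium exchange of the selenoacetal gives a weakly basic, strongly nucleophilic α-selenoalkyllithium that adds 1,2 to the hindered ketone from the face opposite the angular methyl (as nucleophiles add to 17-oxo steroids), which sets C8; the configuration at C9 is not controlled and does not matter.

Step 9
Reactants: 16 (1R,3aR,7aR)-1-[(4S)-6-{[tert-butyl(dimethyl)silyl]oxy}-4-methyl-1-(phenylselanyl)hexyl]-4,4,7a-trimethyl-2,3,3a,4,7,7a-hexahydro-1H-inden-1-ol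
Product: 18 (1S,4aR,8aR)-1-[(3S)-5-{[tert-butyl(dimethyl)silyl]oxy}-3-methylpentyl]-5,5,8a-trimethyl-3,4,4a,5,8,8a-hexahydronaphthalen-2(1H)-one, via C1-epimer mixture 17 (not isolated)
Conditions: AgBF4 (1.5 equiv) on neutral Al2O3, 2,6-di-tert-butylpyridine (2 equiv), CH2Cl2, −20 → 20 °C; filter; then DBU (0.3 equiv), CH2Cl2, 20 °C
Reagents that add atoms: none
Why: Silver-assisted departure of the phenylselanyl group triggers a semipinacol 1,2-shift (seleno-pinacol ring expansion) in which the more substituted, electron-rich carbon C10 migrates from C8 to C9 with retention at C10, as β-hydroxy selenides of 2-substituted cycloalkanones and the D-homoannulation of 17-oxo steroids do, making ring B and the hindered C9–C10 bond; DBU then equilibrates the epimerisable C9 to the equatorial side chain.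

Step 10
Reactants: 18 (1S,4aR,8aR)-1-[(3S)-5-{[tert-butyl(dimethyl)silyl]oxy}-3-methylpentyl]-5,5,8a-trimethyl-3,4,4a,5,8,8a-hexahydronaphthalen-2(1H)-one
Product: 20 (1S,4aR,8aR)-1-[(3S)-5-{[tert-butyl(dimethyl)silyl]oxy}-3-methylpentyl]-5,5,8a-trimethyl-1,4,4a,5,8,8a-hexahydronaphthalen-2-yl trifluoromethanesulfonate, via potassium enolate 19 (not isolated)
Conditions: KN(SiMe3)2 (1.15 equiv), THF, −78 °C; then PhNTf2 (1.2 equiv), −78 → 0 °C
Reagents that add atoms: N-phenylbis(trifluoromethanesulfonimide) O=S(=O)(N(c1ccccc1)S(=O)(=O)C(F)(F)F)C(F)(F)F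
Why: Kinetic deprotonation takes the unhindered C7 methylene rather than the hindered C9 methine next to the quaternary carbon, and O-triflation of the enolate locks the C7=C8 position and the C9 configuration.

Step 11
Reactants: 20 (1S,4aR,8aR)-1-[(3S)-5-{[tert-butyl(dimethyl)silyl]oxy}-3-methylpentyl]-5,5,8a-trimethyl-1,4,4a,5,8,8a-hexahydronaphthalen-2-yl trifluoromethanesulfonate
Product: 22 (1S,4aR,7R,8aR)-1-[(3S)-5-{[tert-butyl(dimethyl)silyl]oxy}-3-methylpentyl]-7-hydroxy-5,5,8a-trimethyl-1,4,4a,5,6,7,8,8a-octahydronaphthalen-2-yl trifluoromethanesulfonate, via alkylborane 21 (not isolated)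
Conditions: 9-BBN (3 equiv), THF, 60 °C; then aq. NaOAc, 30% H2O2, 0 → 20 °C
Reagents that add atoms: hydrogen peroxide OO
Why: Hydroboration–oxidation with the bulky borane places boron on C2, away from the neopentyl C3, and from the face opposite the axial C20 and axial C4 methyls, so oxidation with retention gives the equatorial C2 alcohol; the electron-poor enol triflate is not hydroborated.

Step 12
Reactants: 22 (1S,4aR,7R,8aR)-1-[(3S)-5-{[tert-butyl(dimethyl)silyl]oxy}-3-methylpentyl]-7-hydroxy-5,5,8a-trimethyl-1,4,4a,5,6,7,8,8a-octahydronaphthalen-2-yl trifluoromethanesulfonate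
Product: 23 (3S)-5-[(1S,4aR,7R,8aR)-7-(acetyloxy)-5,5,8a-trimethyl-2-{[(trifluoromethyl)sulfonyl]oxy}-1,4,4a,5,6,7,8,8a-octahydronaphthalen-1-yl]-3-methylpentyl acetate
Conditions: Ac2O (6 equiv), Cu(OTf)2 (5 mol %), CH2Cl2, 0 → 20 °C
Reagents that add atoms: acetic anhydride CC(=O)OC(C)=O
Why: Lewis-acid-catalysed acetylation esterifies the secondary alcohol and exchanges the primary silyl ether directly for acetate; it is done before the acid-sensitive trisubstituted alkene exists.

Step 13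
Reactants: 23 (3S)-5-[(1S,4aR,7R,8aR)-7-(acetyloxy)-5,5,8a-trimethyl-2-{[(trifluoromethyl)sulfonyl]oxy}-1,4,4a,5,6,7,8,8a-octahydronaphthalen-1-yl]-3-methylpentyl acetate
Product: 24 (3S)-5-[(1R,4aR,7R,8aR)-7-(acetyloxy)-2,5,5,8a-tetramethyl-1,4,4a,5,6,7,8,8a-octahydronaphthalen-1-yl]-3-methylpentyl acetate
Conditions: Me2Zn (2.5 equiv), Pd(PPh3)4 (5 mol %), THF, 0 → 50 °C
Reagents that add atoms: dimethylzinc C[Zn]C
Why: Negishi cross-coupling of the alkenyl triflate installs the C17 methyl with the double bond fixed at C7=C8 under neutral conditions that leave both acetates alone; no stereocentre is touched (the C9 descriptor changes from S to R only through priority rules).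

## Compound list

1 | 4-methylcyclohexan-1-one | CC1CCC(=O)CC1 | starting material
2 | (5S)-5-methyloxepan-2-one | C[C@@H]1CCOC(=O)CC1 | intermediate
3 | (4S)-6-hydroxy-4-methylhexanal | OCC[C@@H](C)CCC=O | intermediate
4 | (3S)-3-methyl-6,6-bis(phenylselanyl)hexan-1-ol | OCC[C@@H](C)CCC([Se]c1ccccc1)[Se]c1ccccc1 | intermediate
5 | tert-butyl(dimethyl){[(3S)-3-methyl-6,6-bis(phenylselanyl)hexyl]oxy}silane | CC(C)(C)[Si](C)(C)OCC[C@@H](C)CCC([Se]c1ccccc1)[Se]c1ccccc1 | intermediate
6 | 1-chloro-3-methylbut-2-ene | CC(C)=CCCl | starting material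
7 | (3-methylbut-2-en-1-yl)magnesium chloride | CC(C)=CC[Mg]Cl | intermediate
8 | trimethyl(3-methylbut-2-en-1-yl)silane | CC(C)=CC[Si](C)(C)C | intermediate
9 | 2-methylcyclopent-2-en-1-one | CC1=CCCC1=O | starting material
10 | 3-bromoprop-1-ene | C=CCBr | starting material
11 | trimethyl{[(3R)-2-methyl-3-(2-methylbut-3-en-2-yl)cyclopent-1-en-1-yl]oxy}silane | CC1=C(O[Si](C)(C)C)CC[C@@H]1C(C)(C)C=C | intermediate
12 | lithium (3R)-2-methyl-3-(2-methylbut-3-en-2-yl)cyclopent-1-en-1-olate | CC1=C(O[Li])CC[C@@H]1C(C)(C)C=C | intermediate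
13 | (2R,3R)-2-methyl-3-(2-methylbut-3-en-2-yl)-2-(prop-2-en-1-yl)cyclopentan-1-one | O=C1CC[C@H](C(C)(C)C=C)[C@@]1(C)CC=C | intermediate
14 | (3aR,7aR)-4,4,7a-trimethyl-2,3,3a,4,7,7a-hexahydro-1H-inden-1-one | O=C1CC[C@@H]2C(C)(C)C=CC[C@@]12C | intermediate
15 | [(4S)-6-{[tert-butyl(dimethyl)silyl]oxy}-4-methyl-1-(phenylselanyl)hexyl]lithium | [Li]C([Se]c1ccccc1)CC[C@H](C)CCO[Si](C)(C)C(C)(C)C | intermediate
16 | (1R,3aR,7aR)-1-[(4S)-6-{[tert-butyl(dimethyl)silyl]oxy}-4-methyl-1-(phenylselanyl)hexyl]-4,4,7a-trimethyl-2,3,3a,4,7,7a-hexahydro-1H-inden-1-ol (both epimers at the Se-bearing carbon) | O[C@]1(C([Se]c2ccccc2)CC[C@H](C)CCO[Si](C)(C)C(C)(C)C)CC[C@@H]3C(C)(C)C=CC[C@@]13C | intermediate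
17 | (4aR,8aR)-1-[(3S)-5-{[tert-butyl(dimethyl)silyl]oxy}-3-methylpentyl]-5,5,8a-trimethyl-3,4,4a,5,8,8a-hexahydronaphthalen-2(1H)-one (mixture of C1 epimers) | CC(C)(C)[Si](C)(C)OCC[C@@H](C)CCC1C(=O)CC[C@@H]2C(C)(C)C=CC[C@@]12C | intermediate
18 | (1S,4aR,8aR)-1-[(3S)-5-{[tert-butyl(dimethyl)silyl]oxy}-3-methylpentyl]-5,5,8a-trimethyl-3,4,4a,5,8,8a-hexahydronaphthalen-2(1H)-one | CC(C)(C)[Si](C)(C)OCC[C@@H](C)CC[C@@H]1C(=O)CC[C@@H]2C(C)(C)C=CC[C@@]12C | intermediate
19 | potassium (1S,4aR,8aR)-1-[(3S)-5-{[tert-butyl(dimethyl)silyl]oxy}-3-methylpentyl]-5,5,8a-trimethyl-1,4,4a,5,8,8a-hexahydronaphthalen-2-olate | CC(C)(C)[Si](C)(C)OCC[C@@H](C)CC[C@@H]1C(O[K])=CC[C@@H]2C(C)(C)C=CC[C@@]12C | intermediate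
20 | (1S,4aR,8aR)-1-[(3S)-5-{[tert-butyl(dimethyl)silyl]oxy}-3-methylpentyl]-5,5,8a-trimethyl-1,4,4a,5,8,8a-hexahydronaphthalen-2-yl trifluoromethanesulfonate | CC(C)(C)[Si](C)(C)OCC[C@@H](C)CC[C@@H]1C(OS(=O)(=O)C(F)(F)F)=CC[C@@H]2C(C)(C)C=CC[C@@]12C | intermediate
21 | (1S,4aR,7R,8aR)-7-(9-borabicyclo[3.3.1]nonan-9-yl)-1-[(3S)-5-{[tert-butyl(dimethyl)silyl]oxy}-3-methylpentyl]-5,5,8a-trimethyl-1,4,4a,5,6,7,8,8a-octahydronaphthalen-2-yl trifluoromethanesulfonate | CC(C)(C)[Si](C)(C)OCC[C@@H](C)CC[C@@H]1C(OS(=O)(=O)C(F)(F)F)=CC[C@@H]2C(C)(C)C[C@@H](B3C4CCCC3CCC4)C[C@@]12C | intermediate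
22 | (1S,4aR,7R,8aR)-1-[(3S)-5-{[tert-butyl(dimethyl)silyl]oxy}-3-methylpentyl]-7-hydroxy-5,5,8a-trimethyl-1,4,4a,5,6,7,8,8a-octahydronaphthalen-2-yl trifluoromethanesulfonate | CC(C)(C)[Si](C)(C)OCC[C@@H](C)CC[C@@H]1C(OS(=O)(=O)C(F)(F)F)=CC[C@@H]2C(C)(C)C[C@@H](O)C[C@@]12C | intermediate
23 | (3S)-5-[(1S,4aR,7R,8aR)-7-(acetyloxy)-5,5,8a-trimethyl-2-{[(trifluoromethyl)sulfonyl]oxy}-1,4,4a,5,6,7,8,8a-octahydronaphthalen-1-yl]-3-methylpentyl acetate | CC(=O)OCC[C@@H](C)CC[C@@H]1C(OS(=O)(=O)C(F)(F)F)=CC[C@@H]2C(C)(C)C[C@@H](OC(C)=O)C[C@@]12C | intermediate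
24 | (3S)-5-[(1R,4aR,7R,8aR)-7-(acetyloxy)-2,5,5,8a-tetramethyl-1,4,4a,5,6,7,8,8a-octahydronaphthalen-1-yl]-3-methylpentyl acetate (CNP0220683.1) | CC(=O)OCC[C@@H](C)CC[C@@H]1C(C)=CC[C@@H]2C(C)(C)C[C@@H](OC(C)=O)C[C@@]12C | target

## Step count and risks

Total step count: 13. Longest linear sequence: 10 steps (steps 1–4, then 8–13). The core branch (steps 5–7, then 8–13) is 9 steps.

The three steps most likely to fail:

**Step 6 (the proposed new step).** Risks are low enantioselectivity from achiral silyl-cation catalysis, or slow attack of the bulky silane. The fallback uses known chemistry and sets out from 9 and 8: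
- TiCl4 (1 equiv) in CH2Cl2 at −78 °C gives the racemic Hosomi–Sakurai adduct 2-methyl-3-(2-methylbut-3-en-2-yl)cyclopentan-1-one F1.
- Me3SiCl, NaI and Et3N in MeCN give the more substituted silyl enol ether as the racemate, that is 11 together with its enantiomer trimethyl{[(3S)-2-methyl-3-(2-methylbut-3-en-2-yl)cyclopent-1-en-1-yl]oxy}silane F2.
- MeLi then allyl bromide, as in step 6, pass through 12 and its enantiomer lithium (3S)-2-methyl-3-(2-methylbut-3-en-2-yl)cyclopent-1-en-1-olate F3 to the trans ketone as the racemate, 13 with (2S,3S)-2-methyl-3-(2-methylbut-3-en-2-yl)-2-(prop-2-en-1-yl)cyclopentan-1-one F4.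
- The metathesis of step 7 gives 14 with its enantiomer (3aS,7aS)-4,4,7a-trimethyl-2,3,3a,4,7,7a-hexahydro-1H-inden-1-one F5.
- Preparative HPLC on cellulose tris(3,5-dimethylphenylcarbamate) separates the two. The route is rejoined at 14.

**Step 9.** Risks are epoxide formation or migration of C7 instead of C10. The fallback replaces steps 8 and 9 by a direct Lewis-acid-catalysed diazoalkane homologation and sets out from 3 and 14:
- TBSCl and imidazole convert 3 into (4S)-6-{[tert-butyl(dimethyl)silyl]oxy}-4-methylhexanal F6.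
- Hydrazine hydrate in EtOH gives its hydrazone (4S)-6-{[tert-butyl(dimethyl)silyl]oxy}-4-methylhexanal hydrazone F7.
- Swern-type oxidation ((COCl)2, DMSO, Et3N, −78 °C) gives a cold solution of tert-butyl{[(3S)-6-diazo-3-methylhexyl]oxy}dimethylsilane F8.
- This is added to 14 with Sc(OTf)3 (10 mol %) in toluene at −78 °C. The diazonium betaine formed on the face opposite C20 loses N2 with migration of C10 (the regiochemistry seen in Tiffeneau–Demjanov expansion of 17-oxo steroids) to give 17.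
- DBU equilibration as in step 9 rejoins the route at 18.

**Step 11.** Risks are slow hydroboration of the neopentyl-flanked ring alkene, or boron going to C3. The fallback sets out from 20:
- OsO4 (2 mol %) and N-methylmorpholine N-oxide dihydroxylate from the face opposite the axial methyls to give (1S,4aS,6R,7S,8aR)-1-[(3S)-5-{[tert-butyl(dimethyl)silyl]oxy}-3-methylpentyl]-6,7-dihydroxy-5,5,8a-trimethyl-1,4,4a,5,6,7,8,8a-octahydronaphthalen-2-yl trifluoromethanesulfonate F9.
- Ac2O (1.1 equiv) in pyridine at 0 °C acetylates only the equatorial C2 hydroxyl, giving the 7-acetate F10.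
- 1,1′-Thiocarbonyldiimidazole with DMAP in toluene at 90 °C converts the hindered axial C3 hydroxyl into the 6-O-(imidazol-1-ylcarbonothioyl) derivative F11.
- Bu3SnH and AIBN at 100 °C (Barton–McCombie) remove it to give (1S,4aR,7R,8aR)-7-(acetyloxy)-1-[(3S)-5-{[tert-butyl(dimethyl)silyl]oxy}-3-methylpentyl]-5,5,8a-trimethyl-1,4,4a,5,6,7,8,8a-octahydronaphthalen-2-yl trifluoromethanesulfonate F12.
- Ac2O with Cu(OTf)2, as in step 12, exchanges the silyl ether and rejoins the route at 23.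

Further compounds
F1 | step 6 | 2-methyl-3-(2-methylbut-3-en-2-yl)cyclopentan-1-one (racemic, cis/trans mixture) | CC1C(=O)CCC1C(C)(C)C=C
F2 | step 6 | trimethyl{[(3S)-2-methyl-3-(2-methylbut-3-en-2-yl)cyclopent-1-en-1-yl]oxy}silane (enantiomer of 11) | CC1=C(O[Si](C)(C)C)CC[C@H]1C(C)(C)C=C
F3 | step 6 | lithium (3S)-2-methyl-3-(2-methylbut-3-en-2-yl)cyclopent-1-en-1-olate (enantiomer of 12) | CC1=C(O[Li])CC[C@H]1C(C)(C)C=C
F4 | step 6 | (2S,3S)-2-methyl-3-(2-methylbut-3-en-2-yl)-2-(prop-2-en-1-yl)cyclopentan-1-one (enantiomer of 13) | O=C1CC[C@@H](C(C)(C)C=C)[C@]1(C)CC=C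
F5 | step 6 | (3aS,7aS)-4,4,7a-trimethyl-2,3,3a,4,7,7a-hexahydro-1H-inden-1-one (enantiomer of 14) | O=C1CC[C@H]2C(C)(C)C=CC[C@]12C
F6 | step 9 | (4S)-6-{[tert-butyl(dimethyl)silyl]oxy}-4-methylhexanal | CC(C)(C)[Si](C)(C)OCC[C@@H](C)CCC=O
F7 | step 9 | (4S)-6-{[tert-butyl(dimethyl)silyl]oxy}-4-methylhexanal hydrazone | CC(C)(C)[Si](C)(C)OCC[C@@H](C)CCC=NN
F8 | step 9 | tert-butyl{[(3S)-6-diazo-3-methylhexyl]oxy}dimethylsilane | CC(C)(C)[Si](C)(C)OCC[C@@H](C)CCC=[N+]=[N-]
F9 | step 11 | (1S,4aS,6R,7S,8aR)-1-[(3S)-5-{[tert-butyl(dimethyl)silyl]oxy}-3-methylpentyl]-6,7-dihydroxy-5,5,8a-trimethyl-1,4,4a,5,6,7,8,8a-octahydronaphthalen-2-yl trifluoromethanesulfonate | CC(C)(C)[Si](C)(C)OCC[C@@H](C)CC[C@@H]1C(OS(=O)(=O)C(F)(F)F)=CC[C@@H]2C(C)(C)[C@@H](O)[C@@H](O)C[C@@]12C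
F10 | step 11 | 7-acetate of F9 (6-hydroxy free) | CC(C)(C)[Si](C)(C)OCC[C@@H](C)CC[C@@H]1C(OS(=O)(=O)C(F)(F)F)=CC[C@@H]2C(C)(C)[C@@H](O)[C@@H](OC(C)=O)C[C@@]12C
F11 | step 11 | 6-O-(1H-imidazol-1-ylcarbonothioyl) derivative of F10 | CC(C)(C)[Si](C)(C)OCC[C@@H](C)CC[C@@H]1C(OS(=O)(=O)C(F)(F)F)=CC[C@@H]2C(C)(C)[C@@H](OC(=S)n3ccnc3)[C@@H](OC(C)=O)C[C@@]12C
F12 | step 11 | (1S,4aR,7R,8aR)-7-(acetyloxy)-1-[(3S)-5-{[tert-butyl(dimethyl)silyl]oxy}-3-methylpentyl]-5,5,8a-trimethyl-1,4,4a,5,6,7,8,8a-octahydronaphthalen-2-yl trifluoromethanesulfonate | CC(C)(C)[Si](C)(C)OCC[C@@H](C)CC[C@@H]1C(OS(=O)(=O)C(F)(F)F)=CC[C@@H]2C(C)(C)C[C@@H](OC(C)=O)C[C@@]12C
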